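**Retrosynthetic overview**
1. Target 30 ⇐ desilylation and intramolecular aldol condensation (C1–C10, closes ring A) of 1,5-diketo ester 26.
2. 26 ⇐ cis-fused γ-lactone 20 (C18 tied to the C10 oxygen): the C4 quaternary centre comes from two convex-face enolate alkylations (methallyl, then methyl); the lactone comes from a Ueno–Stork radical cyclisation of allylic alcohol 13, which sets C5.
3. 13 ⇐ enone 12 ⇐ ketone 10 by oxidative excision of the carvone isopropenyl group; the side chain of 10 (C13 by Ru–BINAP hydrogenation) is grown from the methyl ketone of 5.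
4. 5 ⇐ key intermolecular Mukaiyama–Michael addition of silyl enol ether 3 to methyl vinyl ketone 4 (C9–C11 bond, quaternary C9); 3 ⇐ (R)-carvone 1 + Me2CuLi.
5. Ring order: ring B is the carvone ring and is present from the start; ring A is closed last.

Assumption: halimane atom numbers are used in the explanations (C4 ester-bearing quaternary carbon, C5 ring-fusion CH, C8 CHMe, C9 quaternary carbon with the side chain, C10 ring-fusion alkene carbon, C13 side-chain CHMe), which makes the target (4S,5S,8R,9S,13R); centres formed as inconsequential mixtures and destroyed later (carbinol carbon of 7–9 and 28, acetal carbon of 14 and 15, peroxidic carbon of 11 and 25) are left undefined in the SMILES.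

**Route**

Step 1
Reactants: 1 (R)-carvone
Product: 3 trimethyl{[(3R,5R)-2,3-dimethyl-5-(prop-1-en-2-yl)cyclohex-1-en-1-yl]oxy}silane, via lithium enolate 2 (not isolated)
Conditions: Me2CuLi, Et2O, −20 °C; then TMSCl, Et3N, −20 → 0 °C
Reagents that add atoms: lithium dimethylcuprate [Li+].C[Cu-]C; chlorotrimethylsilane C[Si](C)(C)Cl
Why: Cuprate conjugate addition proceeds by axial attack anti to the isopropenyl group, setting C8 (R), and O-silylation traps the enolate regiospecifically as the tetrasubstituted silyl enol ether.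

Step 2
Reactants: 3 trimethyl{[(3R,5R)-2,3-dimethyl-5-(prop-1-en-2-yl)cyclohex-1-en-1-yl]oxy}silane; 4 methyl vinyl ketone
Product: 5 (2S,3R,5R)-2,3-dimethyl-2-(3-oxobutyl)-5-(prop-1-en-2-yl)cyclohexan-1-one
Conditions: BF3·OEt2 (1.1 equiv), i-PrOH (1 equiv), MeNO2/CH2Cl2, −78 °C
Reagents that add atoms: none
Why: Mukaiyama–Michael addition in which the silyl enol ether attacks BF3-activated enone 4 on the face anti to the pseudoaxial vicinal methyl, creating quaternary C9 (S) with the two methyls cis, while the alcohol takes up the silyl group so the 1,5-diketone is released without cyclising.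

Step 3
Reactants: 5 (2S,3R,5R)-2,3-dimethyl-2-(3-oxobutyl)-5-(prop-1-en-2-yl)cyclohexan-1-one
Product: 6 ethyl (2E)-5-[(1S,2R,4R)-1,2-dimethyl-6-oxo-4-(prop-1-en-2-yl)cyclohexyl]-3-methylpent-2-enoate
Conditions: (EtO)2P(O)CH2CO2Et, NaH (anion pre-formed, no excess base), THF, 0 °C → rt
Reagents that add atoms: triethyl phosphonoacetate CCOC(=O)CP(=O)(OCC)OCC
Why: Horner–Wadsworth–Emmons olefination takes place only at the unhindered methyl ketone (the ring ketone is flanked by a quaternary carbon) and gives mainly the E enoate, which is separated from the minor Z isomer by chromatography.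

Step 4
Reactants: 6 ethyl (2E)-5-[(1S,2R,4R)-1,2-dimethyl-6-oxo-4-(prop-1-en-2-yl)cyclohexyl]-3-methylpent-2-enoate
Product: 7 (2E)-5-[(1S,2R,4R)-6-hydroxy-1,2-dimethyl-4-(prop-1-en-2-yl)cyclohexyl]-3-methylpent-2-en-1-ol
Conditions: i-Bu2AlH (4 equiv), CH2Cl2, −78 → 0 °C
Reagents that add atoms: none
Why: Hydride reduction takes the conjugated ester cleanly to the allylic alcohol and also reduces the ring ketone, which is restored in step 7 so its carbinol configuration does not matter.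

Step 5
Reactants: 7 (2E)-5-[(1S,2R,4R)-6-hydroxy-1,2-dimethyl-4-(prop-1-en-2-yl)cyclohexyl]-3-methylpent-2-en-1-ol
Product: 8 (3R)-5-[(1S,2R,4R)-6-hydroxy-1,2-dimethyl-4-(prop-1-en-2-yl)cyclohexyl]-3-methylpentan-1-ol
Conditions: Ru(OAc)2[(S)-BINAP] (1 mol%), H2 (30 atm), MeOH, 25 °C
Reagents that add atoms: none
Why: Noyori asymmetric hydrogenation of a geraniol-type E allylic alcohol, in which the hydroxyl-bound catalyst sets C13 (R) (same sense as geraniol to (R)-citronellol) and leaves the unfunctionalised isopropenyl group untouched.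

Step 6
Reactants: 8 (3R)-5-[(1S,2R,4R)-6-hydroxy-1,2-dimethyl-4-(prop-1-en-2-yl)cyclohexyl]-3-methylpentan-1-ol
Product: 9 (2S,3R,5R)-2-[(3R)-5-{[tert-butyl(diphenyl)silyl]oxy}-3-methylpentyl]-2,3-dimethyl-5-(prop-1-en-2-yl)cyclohexan-1-ol
Conditions: TBDPSCl (1.05 equiv), imidazole, CH2Cl2, 0 °C
Reagents that add atoms: tert-butyl(chloro)diphenylsilane CC(C)(C)[Si](Cl)(c1ccccc1)c1ccccc1
Why: Silyl ether formation is selective for the primary hydroxyl because the secondary alcohol sits next to a quaternary carbon.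

Step 7
Reactants: 9 (2S,3R,5R)-2-[(3R)-5-{[tert-butyl(diphenyl)silyl]oxy}-3-methylpentyl]-2,3-dimethyl-5-(prop-1-en-2-yl)cyclohexan-1-ol
Product: 10 (2S,3R,5R)-2-[(3R)-5-{[tert-butyl(diphenyl)silyl]oxy}-3-methylpentyl]-2,3-dimethyl-5-(prop-1-en-2-yl)cyclohexan-1-one
Conditions: Dess–Martin periodinane, CH2Cl2, rt
Reagents that add atoms: none
Why: Dess–Martin oxidation returns both carbinol epimers to the single ketone under neutral conditions without touching the alkene or the silyl ether.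

Step 8
Reactants: 10 (2S,3R,5R)-2-[(3R)-5-{[tert-butyl(diphenyl)silyl]oxy}-3-methylpentyl]-2,3-dimethyl-5-(prop-1-en-2-yl)cyclohexan-1-one
Product: 12 (5R,6S)-6-[(3R)-5-{[tert-butyl(diphenyl)silyl]oxy}-3-methylpentyl]-5,6-dimethylcyclohex-2-en-1-one, via methoxy hydroperoxide 11 (not isolated)
Conditions: O3, CH2Cl2/MeOH, −78 °C; then Cu(OAc)2·H2O, FeSO4·7H2O, −20 °C → rt
Reagents that add atoms: none
Why: Ozonolysis in methanol followed by the Schreiber-type fragmentation, in which ferrous ion cleaves the hydroperoxide, the alkoxy radical loses methyl acetate and Cu(OAc)2 oxidises the ring radical to the conjugated enone, excising the isopropenyl group and installing the C5=C6 alkene.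

Step 9
Reactants: 12 (5R,6S)-6-[(3R)-5-{[tert-butyl(diphenyl)silyl]oxy}-3-methylpentyl]-5,6-dimethylcyclohex-2-en-1-one
Product: 13 (1S,5R,6S)-6-[(3R)-5-{[tert-butyl(diphenyl)silyl]oxy}-3-methylpentyl]-5,6-dimethylcyclohex-2-en-1-ol
Conditions: NaBH4, CeCl3·7H2O, MeOH, −78 → −40 °C
Reagents that add atoms: none
Why: Luche 1,2-reduction delivers hydride to the carbonyl face opposite the two cis methyl groups on C8 and C9, so the C10 oxygen ends up cis to those methyls.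

Step 10
Reactants: 13 (1S,5R,6S)-6-[(3R)-5-{[tert-butyl(diphenyl)silyl]oxy}-3-methylpentyl]-5,6-dimethylcyclohex-2-en-1-ol
Product: 14 {[(3R)-5-[(1S,2S,6R)-2-(2-bromo-1-ethoxyethoxy)-1,6-dimethylcyclohex-3-en-1-yl]-3-methylpentyl]oxy}(tert-butyl)diphenylsilane
Conditions: ethyl vinyl ether, NBS, CH2Cl2, −40 → 0 °C
Reagents that add atoms: ethyl vinyl ether C=COCC; N-bromosuccinimide BrN1C(=O)CCC1=O
Why: Bromoacetalisation, in which the alcohol captures the bromonium ion of the electron-rich enol ether to give the mixed bromoacetal tether.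

Step 11
Reactants: 14 {[(3R)-5-[(1S,2S,6R)-2-(2-bromo-1-ethoxyethoxy)-1,6-dimethylcyclohex-3-en-1-yl]-3-methylpentyl]oxy}(tert-butyl)diphenylsilane
Product: 15 {[(3R)-5-[(3aR,6R,7S,7aS)-2-ethoxy-6,7-dimethyloctahydro-1-benzofuran-7-yl]-3-methylpentyl]oxy}(tert-butyl)diphenylsilane
Conditions: Bu3SnH (slow addition), AIBN (cat.), PhH, 80 °C
Reagents that add atoms: none
Why: Ueno–Stork radical cyclisation, whose 5-exo-trig closure onto C5 can only give the cis-fused ring, so the new C4–C5 bond is delivered to the face of the C10 oxygen and sets C5.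

Step 12
Reactants: 15 {[(3R)-5-[(3aR,6R,7S,7aS)-2-ethoxy-6,7-dimethyloctahydro-1-benzofuran-7-yl]-3-methylpentyl]oxy}(tert-butyl)diphenylsilane
Product: 16 (3aR,6R,7S,7aS)-7-[(3R)-5-{[tert-butyl(diphenyl)silyl]oxy}-3-methylpentyl]-6,7-dimethylhexahydro-1-benzofuran-2(3H)-one
Conditions: CrO3, H2SO4, H2O, acetone, 0 °C
Reagents that add atoms: water O
Why: Jones oxidation hydrolyses the ethyl acetal and oxidises the lactol to the cis-fused γ-lactone.

Step 13
Reactants: 16 (3aR,6R,7S,7aS)-7-[(3R)-5-{[tert-butyl(diphenyl)silyl]oxy}-3-methylpentyl]-6,7-dimethylhexahydro-1-benzofuran-2(3H)-one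
Product: 18 (3R,3aR,6R,7S,7aS)-7-[(3R)-5-{[tert-butyl(diphenyl)silyl]oxy}-3-methylpentyl]-6,7-dimethyl-3-(2-methylprop-2-en-1-yl)hexahydro-1-benzofuran-2(3H)-one, via lithium enolate 17 (not isolated)
Conditions: LiN(i-Pr)2, THF, −78 °C; then CH2=C(CH3)CH2Br, −78 → −30 °C
Reagents that add atoms: 3-bromo-2-methylprop-1-ene CC(=C)CBr
Why: Lactone enolate alkylation with a reactive allylic bromide installs the C3–C2–C1 unit, and the configuration of the new tertiary centre is erased in the next step.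

Step 14
Reactants: 18 (3R,3aR,6R,7S,7aS)-7-[(3R)-5-{[tert-butyl(diphenyl)silyl]oxy}-3-methylpentyl]-6,7-dimethyl-3-(2-methylprop-2-en-1-yl)hexahydro-1-benzofuran-2(3H)-one
Product: 20 (3S,3aR,6R,7S,7aS)-7-[(3R)-5-{[tert-butyl(diphenyl)silyl]oxy}-3-methylpentyl]-3,6,7-trimethyl-3-(2-methylprop-2-en-1-yl)hexahydro-1-benzofuran-2(3H)-one, via lithium enolate 19 (not isolated)
Conditions: LiN(i-Pr)2, THF, −78 °C; then MeI, −78 → −20 °C
Reagents that add atoms: iodomethane CI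
Why: Second enolate alkylation in which methyl iodide attacks the enolate of the cis-fused bicycle from its convex face (the side of H-5), placing methyl cis to H-5 and the methallyl group on the concave face, which is the C4 configuration of the target.

Step 15
Reactants: 20 (3S,3aR,6R,7S,7aS)-7-[(3R)-5-{[tert-butyl(diphenyl)silyl]oxy}-3-methylpentyl]-3,6,7-trimethyl-3-(2-methylprop-2-en-1-yl)hexahydro-1-benzofuran-2(3H)-one
Product: 21 (1S,2S,3R,6R)-2-[(3R)-5-{[tert-butyl(diphenyl)silyl]oxy}-3-methylpentyl]-6-[(2S)-1-hydroxy-2,4-dimethylpent-4-en-2-yl]-2,3-dimethylcyclohexan-1-ol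
Conditions: LiAlH4, THF, 0 °C → rt
Reagents that add atoms: none
Why: Hydride reduction opens the lactone to the 1,4-diol without affecting any stereocentre.

Step 16
Reactants: 21 (1S,2S,3R,6R)-2-[(3R)-5-{[tert-butyl(diphenyl)silyl]oxy}-3-methylpentyl]-6-[(2S)-1-hydroxy-2,4-dimethylpent-4-en-2-yl]-2,3-dimethylcyclohexan-1-ol
Product: 22 (2S)-2-[(1R,3S,4R)-3-[(3R)-5-{[tert-butyl(diphenyl)silyl]oxy}-3-methylpentyl]-3,4-dimethyl-2-oxocyclohexyl]-2,4-dimethylpent-4-enal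
Conditions: (COCl)2, DMSO, CH2Cl2, −78 °C; then Et3N, −78 → 0 °C
Reagents that add atoms: none
Why: Swern oxidation activates both hydroxyls before base is added, so the keto aldehyde forms without lactol or lactone formation, and the aldehyde has no α-hydrogen to epimerise.

Step 17
Reactants: 22 (2S)-2-[(1R,3S,4R)-3-[(3R)-5-{[tert-butyl(diphenyl)silyl]oxy}-3-methylpentyl]-3,4-dimethyl-2-oxocyclohexyl]-2,4-dimethylpent-4-enal
Product: 23 (2S)-2-[(1R,3S,4R)-3-[(3R)-5-{[tert-butyl(diphenyl)silyl]oxy}-3-methylpentyl]-3,4-dimethyl-2-oxocyclohexyl]-2,4-dimethylpent-4-enoic acid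
Conditions: NaClO2, NaH2PO4, 2-methylbut-2-ene, t-BuOH/H2O, 0 °C → rt
Reagents that add atoms: sodium chlorite [Na+].[O-]Cl=O
Why: Pinnick oxidation converts the neopentyl aldehyde to the acid while the scavenger alkene protects the methallyl group from HOCl.

Step 18
Reactants: 23 (2S)-2-[(1R,3S,4R)-3-[(3R)-5-{[tert-butyl(diphenyl)silyl]oxy}-3-methylpentyl]-3,4-dimethyl-2-oxocyclohexyl]-2,4-dimethylpent-4-enoic acid
Product: 24 methyl (2S)-2-[(1R,3S,4R)-3-[(3R)-5-{[tert-butyl(diphenyl)silyl]oxy}-3-methylpentyl]-3,4-dimethyl-2-oxocyclohexyl]-2,4-dimethylpent-4-enoate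
Conditions: TMSCHN2, PhMe/MeOH (4:1), 0 °C
Reagents that add atoms: (trimethylsilyl)diazomethane C[Si](C)(C)C=[N+]=[N-]
Why: Diazoalkane esterification methylates the hindered acid under neutral conditions, avoiding base that could epimerise C5 next to the ketone.

Step 19
Reactants: 24 methyl (2S)-2-[(1R,3S,4R)-3-[(3R)-5-{[tert-butyl(diphenyl)silyl]oxy}-3-methylpentyl]-3,4-dimethyl-2-oxocyclohexyl]-2,4-dimethylpent-4-enoate
Product: 26 methyl (2S)-2-[(1R,3S,4R)-3-[(3R)-5-{[tert-butyl(diphenyl)silyl]oxy}-3-methylpentyl]-3,4-dimethyl-2-oxocyclohexyl]-2-methyl-4-oxopentanoate, via ozonide 25 (not isolated)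
Conditions: O3, CH2Cl2, −78 °C; then PPh3, −78 °C → rt
Reagents that add atoms: ozone [O-][O+]=O
Why: Ozonolysis with reductive work-up cleaves the only alkene and unveils the methyl ketone of the C1–C3 unit.

Step 20
Reactants: 26 methyl (2S)-2-[(1R,3S,4R)-3-[(3R)-5-{[tert-butyl(diphenyl)silyl]oxy}-3-methylpentyl]-3,4-dimethyl-2-oxocyclohexyl]-2-methyl-4-oxopentanoate
Product: 29 methyl (1S,5S,6R,8aS)-5-[(3R)-5-{[tert-butyl(diphenyl)silyl]oxy}-3-methylpentyl]-1,5,6-trimethyl-3-oxo-1,2,3,5,6,7,8,8a-octahydronaphthalene-1-carboxylate, via lithium enolate 27 (not isolated), via ketol 28 (not isolated)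
Conditions: LiN(SiMe3)2 (1.1 equiv), THF, −78 → −20 °C; AcOH quench; then p-TsOH·H2O (cat.), PhH, 40 °C
Reagents that add atoms: none
Why: Intramolecular aldol condensation in which kinetic deprotonation occurs only at the methyl group, the enolate closes ring A onto the C10 ketone faster than it attacks the hindered ester, and mild acid dehydrates the tertiary ketol to the conjugated enone without base that could epimerise C5.

Step 21
Reactants: 29 methyl (1S,5S,6R,8aS)-5-[(3R)-5-{[tert-butyl(diphenyl)silyl]oxy}-3-methylpentyl]-1,5,6-trimethyl-3-oxo-1,2,3,5,6,7,8,8a-octahydronaphthalene-1-carboxylate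
Product: 30 methyl (1S,5S,6R,8aS)-5-[(3R)-5-hydroxy-3-methylpentyl]-1,5,6-trimethyl-3-oxo-1,2,3,5,6,7,8,8a-octahydronaphthalene-1-carboxylate
Conditions: HF·pyridine, THF/pyridine, 0 °C → rt
Reagents that add atoms: none
Why: Fluoride-mediated desilylation under buffered non-basic conditions frees the primary alcohol and leaves the enone, the ester and the γ-stereocentre C5 untouched.

**Compound list**
1 | (R)-carvone, (5R)-2-methyl-5-(prop-1-en-2-yl)cyclohex-2-en-1-one | CC1=CC[C@H](CC1=O)C(C)=C | starting material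
2 | lithium (3R,5R)-2,3-dimethyl-5-(prop-1-en-2-yl)cyclohex-1-en-1-olate | [Li+].[O-]C1=C(C)[C@H](C)C[C@@H](C(C)=C)C1 | intermediate
3 | trimethyl{[(3R,5R)-2,3-dimethyl-5-(prop-1-en-2-yl)cyclohex-1-en-1-yl]oxy}silane | C[Si](C)(C)OC1=C(C)[C@H](C)C[C@@H](C(C)=C)C1 | intermediate
4 | methyl vinyl ketone (but-3-en-2-one) | CC(=O)C=C | starting material
5 | (2S,3R,5R)-2,3-dimethyl-2-(3-oxobutyl)-5-(prop-1-en-2-yl)cyclohexan-1-one | O=C1[C@@](C)(CCC(C)=O)[C@H](C)C[C@@H](C(C)=C)C1 | intermediate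
6 | ethyl (2E)-5-[(1S,2R,4R)-1,2-dimethyl-6-oxo-4-(prop-1-en-2-yl)cyclohexyl]-3-methylpent-2-enoate | CCOC(=O)/C=C(\C)CC[C@@]1(C)[C@H](C)C[C@@H](C(C)=C)CC1=O | intermediate
7 | (2E)-5-[(1S,2R,4R)-6-hydroxy-1,2-dimethyl-4-(prop-1-en-2-yl)cyclohexyl]-3-methylpent-2-en-1-ol (both carbinol epimers) | OC/C=C(\C)CC[C@@]1(C)[C@H](C)C[C@@H](C(C)=C)CC1O | intermediate
8 | (3R)-5-[(1S,2R,4R)-6-hydroxy-1,2-dimethyl-4-(prop-1-en-2-yl)cyclohexyl]-3-methylpentan-1-ol (both carbinol epimers) | OCC[C@H](C)CC[C@@]1(C)[C@H](C)C[C@@H](C(C)=C)CC1O | intermediate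
9 | (2S,3R,5R)-2-[(3R)-5-{[tert-butyl(diphenyl)silyl]oxy}-3-methylpentyl]-2,3-dimethyl-5-(prop-1-en-2-yl)cyclohexan-1-ol (both carbinol epimers) | CC(C)(C)[Si](c1ccccc1)(c1ccccc1)OCC[C@H](C)CC[C@@]1(C)[C@H](C)C[C@@H](C(C)=C)CC1O | intermediate
10 | (2S,3R,5R)-2-[(3R)-5-{[tert-butyl(diphenyl)silyl]oxy}-3-methylpentyl]-2,3-dimethyl-5-(prop-1-en-2-yl)cyclohexan-1-one | CC(C)(C)[Si](c1ccccc1)(c1ccccc1)OCC[C@H](C)CC[C@@]1(C)[C@H](C)C[C@@H](C(C)=C)CC1=O | intermediate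
11 | (2S,3R,5R)-2-[(3R)-5-{[tert-butyl(diphenyl)silyl]oxy}-3-methylpentyl]-5-(1-hydroperoxy-1-methoxyethyl)-2,3-dimethylcyclohexan-1-one | CC(C)(C)[Si](c1ccccc1)(c1ccccc1)OCC[C@H](C)CC[C@@]1(C)[C@H](C)C[C@@H](C(C)(OC)OO)CC1=O | intermediate
12 | (5R,6S)-6-[(3R)-5-{[tert-butyl(diphenyl)silyl]oxy}-3-methylpentyl]-5,6-dimethylcyclohex-2-en-1-one | CC(C)(C)[Si](c1ccccc1)(c1ccccc1)OCC[C@H](C)CC[C@@]1(C)[C@H](C)CC=CC1=O | intermediate
13 | (1S,5R,6S)-6-[(3R)-5-{[tert-butyl(diphenyl)silyl]oxy}-3-methylpentyl]-5,6-dimethylcyclohex-2-en-1-ol | CC(C)(C)[Si](c1ccccc1)(c1ccccc1)OCC[C@H](C)CC[C@@]1(C)[C@H](C)CC=C[C@@H]1O | intermediate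
14 | {[(3R)-5-[(1S,2S,6R)-2-(2-bromo-1-ethoxyethoxy)-1,6-dimethylcyclohex-3-en-1-yl]-3-methylpentyl]oxy}(tert-butyl)diphenylsilane | CC(C)(C)[Si](c1ccccc1)(c1ccccc1)OCC[C@H](C)CC[C@@]1(C)[C@H](C)CC=C[C@@H]1OC(CBr)OCC | intermediate
15 | {[(3R)-5-[(3aR,6R,7S,7aS)-2-ethoxy-6,7-dimethyloctahydro-1-benzofuran-7-yl]-3-methylpentyl]oxy}(tert-butyl)diphenylsilane | CC(C)(C)[Si](c1ccccc1)(c1ccccc1)OCC[C@H](C)CC[C@@]1(C)[C@H](C)CC[C@@H]2CC(OCC)O[C@H]12 | intermediate
16 | (3aR,6R,7S,7aS)-7-[(3R)-5-{[tert-butyl(diphenyl)silyl]oxy}-3-methylpentyl]-6,7-dimethylhexahydro-1-benzofuran-2(3H)-one | CC(C)(C)[Si](c1ccccc1)(c1ccccc1)OCC[C@H](C)CC[C@@]1(C)[C@H](C)CC[C@@H]2CC(=O)O[C@H]12 | intermediate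
17 | lithium enolate of lactone 16 | [Li+].CC(C)(C)[Si](c1ccccc1)(c1ccccc1)OCC[C@H](C)CC[C@@]1(C)[C@H](C)CC[C@@H]2C=C([O-])O[C@H]12 | intermediate
18 | (3R,3aR,6R,7S,7aS)-7-[(3R)-5-{[tert-butyl(diphenyl)silyl]oxy}-3-methylpentyl]-6,7-dimethyl-3-(2-methylprop-2-en-1-yl)hexahydro-1-benzofuran-2(3H)-one | CC(C)(C)[Si](c1ccccc1)(c1ccccc1)OCC[C@H](C)CC[C@@]1(C)[C@H](C)CC[C@@H]2[C@@H](CC(C)=C)C(=O)O[C@H]12 | intermediate
19 | lithium enolate of lactone 18 | [Li+].CC(C)(C)[Si](c1ccccc1)(c1ccccc1)OCC[C@H](C)CC[C@@]1(C)[C@H](C)CC[C@@H]2C(CC(C)=C)=C([O-])O[C@H]12 | intermediate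
20 | (3S,3aR,6R,7S,7aS)-7-[(3R)-5-{[tert-butyl(diphenyl)silyl]oxy}-3-methylpentyl]-3,6,7-trimethyl-3-(2-methylprop-2-en-1-yl)hexahydro-1-benzofuran-2(3H)-one | CC(C)(C)[Si](c1ccccc1)(c1ccccc1)OCC[C@H](C)CC[C@@]1(C)[C@H](C)CC[C@@H]2[C@](C)(CC(C)=C)C(=O)O[C@H]12 | intermediate
21 | (1S,2S,3R,6R)-2-[(3R)-5-{[tert-butyl(diphenyl)silyl]oxy}-3-methylpentyl]-6-[(2S)-1-hydroxy-2,4-dimethylpent-4-en-2-yl]-2,3-dimethylcyclohexan-1-ol | CC(C)(C)[Si](c1ccccc1)(c1ccccc1)OCC[C@H](C)CC[C@@]1(C)[C@H](C)CC[C@H]([C@@](C)(CO)CC(C)=C)[C@@H]1O | intermediate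
22 | (2S)-2-[(1R,3S,4R)-3-[(3R)-5-{[tert-butyl(diphenyl)silyl]oxy}-3-methylpentyl]-3,4-dimethyl-2-oxocyclohexyl]-2,4-dimethylpent-4-enal | CC(C)(C)[Si](c1ccccc1)(c1ccccc1)OCC[C@H](C)CC[C@@]1(C)[C@H](C)CC[C@H]([C@@](C)(C=O)CC(C)=C)C1=O | intermediate
23 | (2S)-2-[(1R,3S,4R)-3-[(3R)-5-{[tert-butyl(diphenyl)silyl]oxy}-3-methylpentyl]-3,4-dimethyl-2-oxocyclohexyl]-2,4-dimethylpent-4-enoic acid | CC(C)(C)[Si](c1ccccc1)(c1ccccc1)OCC[C@H](C)CC[C@@]1(C)[C@H](C)CC[C@H]([C@@](C)(C(O)=O)CC(C)=C)C1=O | intermediate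
24 | methyl (2S)-2-[(1R,3S,4R)-3-[(3R)-5-{[tert-butyl(diphenyl)silyl]oxy}-3-methylpentyl]-3,4-dimethyl-2-oxocyclohexyl]-2,4-dimethylpent-4-enoate | CC(C)(C)[Si](c1ccccc1)(c1ccccc1)OCC[C@H](C)CC[C@@]1(C)[C@H](C)CC[C@H]([C@@](C)(C(=O)OC)CC(C)=C)C1=O | intermediate
25 | methyl (2S)-2-[(1R,3S,4R)-3-[(3R)-5-{[tert-butyl(diphenyl)silyl]oxy}-3-methylpentyl]-3,4-dimethyl-2-oxocyclohexyl]-2-methyl-3-(3-methyl-1,2,4-trioxolan-3-yl)propanoate | CC(C)(C)[Si](c1ccccc1)(c1ccccc1)OCC[C@H](C)CC[C@@]1(C)[C@H](C)CC[C@H]([C@@](C)(C(=O)OC)CC2(C)OCOO2)C1=O | intermediate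
26 | methyl (2S)-2-[(1R,3S,4R)-3-[(3R)-5-{[tert-butyl(diphenyl)silyl]oxy}-3-methylpentyl]-3,4-dimethyl-2-oxocyclohexyl]-2-methyl-4-oxopentanoate | CC(C)(C)[Si](c1ccccc1)(c1ccccc1)OCC[C@H](C)CC[C@@]1(C)[C@H](C)CC[C@H]([C@@](C)(C(=O)OC)CC(C)=O)C1=O | intermediate
27 | lithium enolate of the methyl ketone of 26 (terminal pent-1-en-2-olate) | [Li+].CC(C)(C)[Si](c1ccccc1)(c1ccccc1)OCC[C@H](C)CC[C@@]1(C)[C@H](C)CC[C@H]([C@@](C)(C(=O)OC)CC(=C)[O-])C1=O | intermediate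
28 | methyl (1S,5S,6R,8aR)-5-[(3R)-5-{[tert-butyl(diphenyl)silyl]oxy}-3-methylpentyl]-4a-hydroxy-1,5,6-trimethyl-3-oxodecahydronaphthalene-1-carboxylate | COC(=O)[C@@]1(C)CC(=O)CC2(O)[C@@H]1CC[C@@H](C)[C@]2(C)CC[C@@H](C)CCO[Si](c1ccccc1)(c1ccccc1)C(C)(C)C | intermediate
29 | methyl (1S,5S,6R,8aS)-5-[(3R)-5-{[tert-butyl(diphenyl)silyl]oxy}-3-methylpentyl]-1,5,6-trimethyl-3-oxo-1,2,3,5,6,7,8,8a-octahydronaphthalene-1-carboxylate | COC(=O)[C@@]1(C)CC(=O)C=C2[C@@H]1CC[C@@H](C)[C@]2(C)CC[C@@H](C)CCO[Si](c1ccccc1)(c1ccccc1)C(C)(C)C | intermediate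
30 | methyl (1S,5S,6R,8aS)-5-[(3R)-5-hydroxy-3-methylpentyl]-1,5,6-trimethyl-3-oxo-1,2,3,5,6,7,8,8a-octahydronaphthalene-1-carboxylate | COC(=O)[C@@]1(C)CC(=O)C=C2[C@@H]1CC[C@@H](C)[C@]2(C)CC[C@@H](C)CCO | target

**Totals**
Total step count: 21. Longest linear sequence: 21 steps (from 1; 4 enters in step 2).

**Steps most likely to fail and fallbacks**

Step 2 (Lewis-acid Michael addition forming the quaternary carbon; the isopropenyl group and enone 4 can polymerise or ionise). The fallback replaces the Michael addition by an enolate alkylation. It sets out from 3: MeLi in THF at 0 °C regenerates lithium enolate 2, which is alkylated (HMPA, −20 °C → rt) with 2-(2-iodoethyl)-2-methyl-1,3-dioxolane, again anti to the vicinal methyl, to give (2S,3R,5R)-2,3-dimethyl-2-[2-(2-methyl-1,3-dioxolan-2-yl)ethyl]-5-(prop-1-en-2-yl)cyclohexan-1-one F1. PPTS in wet acetone then removes the ketal and the route is rejoined at 5.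

Step 8 (the Fe/Cu fragmentation usually gives moderate yields, and the C5 centre then depends on the facial selectivity of step 9). The fallback keeps the isopropenyl group as a control element and bypasses steps 8 to 12. It sets out from 10:
- LiN(i-Pr)2 in THF at −78 °C gives the lithium enolate of ketone 10 F2, which is alkylated with methyl bromoacetate trans to the adjacent isopropenyl group (the diequatorial isomer, which can also be reached by equilibration with DBU). The product is methyl 2-[(1S,3S,4R,6R)-3-[(3R)-5-{[tert-butyl(diphenyl)silyl]oxy}-3-methylpentyl]-3,4-dimethyl-2-oxo-6-(prop-1-en-2-yl)cyclohexyl]acetate F3.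
- NaBH4 in MeOH attacks from the face opposite the axial C8 methyl to give methyl 2-[(1S,2S,3S,4R,6R)-3-[(3R)-5-{[tert-butyl(diphenyl)silyl]oxy}-3-methylpentyl]-2-hydroxy-3,4-dimethyl-6-(prop-1-en-2-yl)cyclohexyl]acetate F4. With catalytic p-TsOH this closes to the cis-fused lactone (3aS,4R,6R,7S,7aS)-7-[(3R)-5-{[tert-butyl(diphenyl)silyl]oxy}-3-methylpentyl]-6,7-dimethyl-4-(prop-1-en-2-yl)hexahydro-1-benzofuran-2(3H)-one F5.
- Ozonolysis in MeOH at −78 °C gives (3aS,4R,6R,7S,7aS)-7-[(3R)-5-{[tert-butyl(diphenyl)silyl]oxy}-3-methylpentyl]-4-(1-hydroperoxy-1-methoxyethyl)-6,7-dimethylhexahydro-1-benzofuran-2(3H)-one F6. FeSO4·7H2O and PhSH then replace the former isopropenyl group by hydrogen (hydrodealkenylation), and the route is rejoined at 16.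

Step 20 (aldol closure onto a ketone flanked by a quaternary and a heavily substituted carbon; retro-aldol and Claisen attack on the ester compete). The fallback switches from the reversible anionic aldol to a Lewis-acid Mukaiyama aldol that activates the hindered ketone. It sets out from 26: LiN(SiMe3)2 at −78 °C gives 27, which is trapped with TMSCl as methyl (2S)-2-[(1R,3S,4R)-3-[(3R)-5-{[tert-butyl(diphenyl)silyl]oxy}-3-methylpentyl]-3,4-dimethyl-2-oxocyclohexyl]-2-methyl-4-[(trimethylsilyl)oxy]pent-4-enoate F7. TiCl4 in CH2Cl2 at −78 °C closes ring A, aqueous work-up gives ketol 28, and the route is rejoined there (acid dehydration to 29 as in step 20).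

**Further compounds**
F1 | step 2 | (2S,3R,5R)-2,3-dimethyl-2-[2-(2-methyl-1,3-dioxolan-2-yl)ethyl]-5-(prop-1-en-2-yl)cyclohexan-1-one | O=C1[C@@](C)(CCC2(C)OCCO2)[C@H](C)C[C@@H](C(C)=C)C1
F2 | step 8 | lithium enolate of ketone 10 | [Li+].CC(C)(C)[Si](c1ccccc1)(c1ccccc1)OCC[C@H](C)CC[C@@]1(C)[C@H](C)C[C@@H](C(C)=C)C=C1[O-]
F3 | step 8 | methyl 2-[(1S,3S,4R,6R)-3-[(3R)-5-{[tert-butyl(diphenyl)silyl]oxy}-3-methylpentyl]-3,4-dimethyl-2-oxo-6-(prop-1-en-2-yl)cyclohexyl]acetate | CC(C)(C)[Si](c1ccccc1)(c1ccccc1)OCC[C@H](C)CC[C@@]1(C)[C@H](C)C[C@@H](C(C)=C)[C@H](CC(=O)OC)C1=O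
F4 | step 8 | methyl 2-[(1S,2S,3S,4R,6R)-3-[(3R)-5-{[tert-butyl(diphenyl)silyl]oxy}-3-methylpentyl]-2-hydroxy-3,4-dimethyl-6-(prop-1-en-2-yl)cyclohexyl]acetate | CC(C)(C)[Si](c1ccccc1)(c1ccccc1)OCC[C@H](C)CC[C@@]1(C)[C@H](C)C[C@@H](C(C)=C)[C@H](CC(=O)OC)[C@@H]1O
F5 | step 8 | (3aS,4R,6R,7S,7aS)-7-[(3R)-5-{[tert-butyl(diphenyl)silyl]oxy}-3-methylpentyl]-6,7-dimethyl-4-(prop-1-en-2-yl)hexahydro-1-benzofuran-2(3H)-one | CC(C)(C)[Si](c1ccccc1)(c1ccccc1)OCC[C@H](C)CC[C@@]1(C)[C@H](C)C[C@@H](C(C)=C)[C@@H]2CC(=O)O[C@H]12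
F6 | step 8 | (3aS,4R,6R,7S,7aS)-7-[(3R)-5-{[tert-butyl(diphenyl)silyl]oxy}-3-methylpentyl]-4-(1-hydroperoxy-1-methoxyethyl)-6,7-dimethylhexahydro-1-benzofuran-2(3H)-one | CC(C)(C)[Si](c1ccccc1)(c1ccccc1)OCC[C@H](C)CC[C@@]1(C)[C@H](C)C[C@@H](C(C)(OC)OO)[C@@H]2CC(=O)O[C@H]12
F7 | step 20 | methyl (2S)-2-[(1R,3S,4R)-3-[(3R)-5-{[tert-butyl(diphenyl)silyl]oxy}-3-methylpentyl]-3,4-dimethyl-2-oxocyclohexyl]-2-methyl-4-[(trimethylsilyl)oxy]pent-4-enoate | CC(C)(C)[Si](c1ccccc1)(c1ccccc1)OCC[C@H](C)CC[C@@]1(C)[C@H](C)CC[C@H]([C@@](C)(C(=O)OC)CC(=C)O[Si](C)(C)C)C1=O
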